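**Retrosynthetic overview**
1. Last step: the ester C–O bond is formed by Yamaguchi coupling of dienoic acid 29 (C9) with trienone alcohol 22 (C15).
2. 22 comes from C6 ketone 21 by face-selective Luche reduction; the isopropylidene comes from acetone by aldol addition and E1cB elimination on dienone ketal 15.
3. Ring A is present first, as dearomatised hydroquinone (quinone monoketal 3); a copper-catalysed asymmetric Me2Zn addition sets the secondary methyl, then the alpha-prime methyl is added.
4. Ring B is closed second: Michael addition of the ring A dienolate to silyl enone 11 sets the quaternary centre, then aldol condensation gives the linear dienone directly.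
5. 29 comes from (S)-2-methylbutanal 26 and phosphonocrotonate 24 (vinylogous Horner–Wadsworth–Emmons); 11 comes from (1-bromovinyl)trimethylsilane and acetaldehyde.

**Assumption:** the (S,R,R)-phosphoramidite is taken to show the same facial sense on dienone 3 as on cyclohex-2-enone, which gives (5R)-4; if the sense is opposite, the mirror-image ligand is used.

**Step 1**
Reactants: 1 hydroquinone (benzene-1,4-diol)
Product: 2 4-methoxyphenol
Conditions: Me2SO4 (1.0 equiv), NaOH (1.0 equiv), H2O, 20 °C
Reagents that add atoms: dimethyl sulfate COS(=O)(=O)OC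
Why: Williamson-type O-methylation of the monophenoxide, limited to the mono-ether by stoichiometry, with the diol and diether removed by extraction and distillation.

**Step 2**
Reactants: 2 4-methoxyphenol
Product: 3 4,4-dimethoxycyclohexa-2,5-dien-1-one
Conditions: PhI(OAc)2 (1.1 equiv), MeOH, 0 °C
Reagents that add atoms: methanol CO
Why: hypervalent-iodine oxidative dearomatisation in which methanol adds para to the phenol oxygen to give the quinone monoketal.

**Step 3**
Reactants: 3 4,4-dimethoxycyclohexa-2,5-dien-1-one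
Product: 4 (5R)-4,4-dimethoxy-5-methylcyclohex-2-en-1-one
Conditions: Cu(OTf)2 (2 mol%), (S)-(1,1'-binaphthalene-2,2'-diyl) N,N-bis[(R)-1-phenylethyl]phosphoramidite (4 mol%), Me2Zn (1.5 equiv), toluene, −25 °C; then H2O
Reagents that add atoms: dimethylzinc C[Zn]C
Why: copper-catalysed asymmetric conjugate addition desymmetrises the prochiral dienone, and the ligand sets the methyl-bearing centre as R.

**Step 4**
Reactants: 4 (5R)-4,4-dimethoxy-5-methylcyclohex-2-en-1-one
Product: 6 (5R,6R)-4,4-dimethoxy-5,6-dimethylcyclohex-2-en-1-one, via lithium dienolate 5 (not isolated)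
Conditions: LiN(i-Pr)2 (1.1 equiv), THF, −78 °C; MeI (1.5 equiv), −78 → −20 °C
Reagents that add atoms: iodomethane CI
Why: kinetic alpha-prime deprotonation (the gamma position is blocked by the ketal) and SN2 enolate alkylation give mainly the trans isomer, and the C6 centre is flattened again in step 7 so the minor cis epimer is carried along.

**Step 5**
Reactants: 7 (1-bromovinyl)trimethylsilane; 8 acetaldehyde
Product: 10 3-(trimethylsilyl)but-3-en-2-ol (racemic), via Grignard reagent 9 (not isolated)
Conditions: Mg, THF, reflux; then MeCHO, 0 °C; then H2O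
Reagents that add atoms: none
Why: Grignard formation from the vinyl bromide and 1,2-addition to the aldehyde.

**Step 6**
Reactants: 10 3-(trimethylsilyl)but-3-en-2-ol
Product: 11 3-(trimethylsilyl)but-3-en-2-one
Conditions: Dess–Martin periodinane (1.2 equiv), CH2Cl2, 0 → 20 °C
Reagents that add atoms: none
Why: mild oxidation of the secondary allylic alcohol gives the alpha-silyl enone (Stork–Ganem Michael acceptor) without polymerising it.

**Step 7**
Reactants: 6 (5R,6R)-4,4-dimethoxy-5,6-dimethylcyclohex-2-en-1-one; 11 3-(trimethylsilyl)but-3-en-2-one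
Product: 13 (5R,6R)-4,4-dimethoxy-5,6-dimethyl-6-[3-oxo-2-(trimethylsilyl)butyl]cyclohex-2-en-1-one, via lithium dienolate 12 (not isolated)
Conditions: LiN(i-Pr)2 (1.05 equiv), THF, −78 °C; then 11 (1.2 equiv), −78 °C; AcOH quench at −78 °C
Reagents that add atoms: none
Why: Michael addition of the cross-conjugated dienolate to the silyl enone occurs anti to the pseudoaxial C5 methyl, which sets the quaternary centre (6R) with the two methyl groups cis.

**Step 8**
Reactants: 13 (5R,6R)-4,4-dimethoxy-5,6-dimethyl-6-[3-oxo-2-(trimethylsilyl)butyl]cyclohex-2-en-1-one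
Product: 15 (4aR,5R)-6,6-dimethoxy-4a,5-dimethyl-4,4a,5,6-tetrahydronaphthalen-2(3H)-one, via diketone 14 (not isolated)
Conditions: KOH (5% in MeOH), 20 → 60 °C
Reagents that add atoms: none
Why: methoxide removes the silyl group and the methyl ketone then undergoes intramolecular aldol condensation onto the ring carbonyl (Robinson annulation), which closes ring B as the linear dienone without touching a stereocentre.

**Step 9**
Reactants: 15 (4aR,5R)-6,6-dimethoxy-4a,5-dimethyl-4,4a,5,6-tetrahydronaphthalen-2(3H)-one; 16 acetone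
Product: 18 (4aR,5R)-3-(2-hydroxypropan-2-yl)-6,6-dimethoxy-4a,5-dimethyl-4,4a,5,6-tetrahydronaphthalen-2(3H)-one (both C3 epimers), via lithium enolate 17 (not isolated)
Conditions: LiN(i-Pr)2 (1.1 equiv), THF, −78 °C; acetone (3 equiv), −78 °C; AcOH quench at −78 °C
Reagents that add atoms: none
Why: C3 carries the only enolisable hydrogens, so kinetic deprotonation and aldol addition to acetone occur there, and the cold quench prevents retro-aldol cleavage.

**Step 10**
Reactants: 18 (4aR,5R)-3-(2-hydroxypropan-2-yl)-6,6-dimethoxy-4a,5-dimethyl-4,4a,5,6-tetrahydronaphthalen-2(3H)-one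
Product: 20 (4aR,5R)-6,6-dimethoxy-4a,5-dimethyl-3-(propan-2-ylidene)-4,4a,5,6-tetrahydronaphthalen-2(3H)-one, via mesylate 19 (not isolated)
Conditions: MsCl (2 equiv), Et3N (3 equiv), CH2Cl2, 0 °C; then DBU (3 equiv), 20 °C
Reagents that add atoms: none
Why: sulfene mesylation of the tertiary alcohol and E1cB elimination through the C3 enolate give the conjugated isopropylidene and remove the C3 epimer mixture.

**Step 11**
Reactants: 20 (4aR,5R)-6,6-dimethoxy-4a,5-dimethyl-3-(propan-2-ylidene)-4,4a,5,6-tetrahydronaphthalen-2(3H)-one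
Product: 21 (4aR,5R)-4a,5-dimethyl-3-(propan-2-ylidene)-4,4a-dihydronaphthalene-2,6(3H,5H)-dione
Conditions: aq HCl (1 M), THF, 0 → 20 °C
Reagents that add atoms: water O
Why: acid-catalysed hydrolysis of the dimethyl ketal, run cold and briefly so that the C5 centre next to the new ketone does not epimerise.

**Step 12**
Reactants: 21 (4aR,5R)-4a,5-dimethyl-3-(propan-2-ylidene)-4,4a-dihydronaphthalene-2,6(3H,5H)-dione
Product: 22 (4aR,5R,6S)-6-hydroxy-4a,5-dimethyl-3-(propan-2-ylidene)-4,4a,5,6-tetrahydronaphthalen-2(3H)-one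
Conditions: NaBH4 (1.0 equiv), CeCl3·7H2O (1.1 equiv), MeOH/CH2Cl2, −78 °C
Reagents that add atoms: none
Why: Luche 1,2-reduction attacks the unhindered C6 carbonyl from the face opposite the pseudoaxial angular methyl, which places the hydroxyl cis to both methyl groups (6S), while the cross-conjugated C2 carbonyl is shielded by the isopropylidene and does not react.

**Step 13**
Reactants: 23 methyl (E)-4-bromobut-2-enoate
Product: 24 methyl (E)-4-(diethoxyphosphoryl)but-2-enoate
Conditions: P(OEt)3 (1.1 equiv), neat, 120 °C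
Reagents that add atoms: triethyl phosphite CCOP(OCC)OCC
Why: Michaelis–Arbuzov reaction of the allylic bromide.

**Step 14**
Reactants: 25 (S)-2-methylbutan-1-ol
Product: 26 (S)-2-methylbutanal
Conditions: TEMPO (2,2,6,6-tetramethylpiperidin-1-oxyl, 1 mol%), KBr (10 mol%), aq NaOCl (1.1 equiv), NaHCO3, CH2Cl2, 0 °C
Reagents that add atoms: none
Why: Anelli oxidation under buffered two-phase conditions gives the alpha-branched aldehyde without racemisation, and the stereocentre comes from the chiral pool.

**Step 15**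
Reactants: 26 (S)-2-methylbutanal; 24 methyl (E)-4-(diethoxyphosphoryl)but-2-enoate
Product: 28 methyl (2E,4E,6S)-6-methylocta-2,4-dienoate, via phosphonate anion 27 (not isolated)
Conditions: LiN(SiMe3)2 (1.05 equiv), THF, −78 °C; then 26, −78 → 0 °C
Reagents that add atoms: none
Why: vinylogous Horner–Wadsworth–Emmons olefination forms the new double bond E and keeps the existing one E, and the low temperature preserves the alpha stereocentre.

**Step 16**
Reactants: 28 methyl (2E,4E,6S)-6-methylocta-2,4-dienoate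
Product: 29 (2E,4E,6S)-6-methylocta-2,4-dienoic acid
Conditions: LiOH·H2O (3 equiv), THF/MeOH/H2O, 20 °C; then aq HCl to pH 3
Reagents that add atoms: lithium hydroxide [Li+].[OH-]
Why: saponification of the methyl ester, with the remote stereocentre and the diene geometry unaffected.

**Step 17**
Reactants: 29 (2E,4E,6S)-6-methylocta-2,4-dienoic acid; 22 (4aR,5R,6S)-6-hydroxy-4a,5-dimethyl-3-(propan-2-ylidene)-4,4a,5,6-tetrahydronaphthalen-2(3H)-one
Product: 31 (1R,2S,8aR)-1,8a-dimethyl-6-oxo-7-(propan-2-ylidene)-1,2,6,7,8,8a-hexahydronaphthalen-2-yl (2E,4E,6S)-6-methylocta-2,4-dienoate, via mixed anhydride 30 (not isolated)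
Conditions: 2,4,6-trichlorobenzoyl chloride (1.3 equiv), Et3N (2.5 equiv), toluene, 20 °C; then 22, 4-(dimethylamino)pyridine (1.5 equiv), toluene, 20 → 40 °C
Reagents that add atoms: none
Why: Yamaguchi esterification acylates the hindered carbinol oxygen through the mixed anhydride and the acylpyridinium, so the C–O bond of 22 is not broken and its configuration is retained.

**Compound list**
1 | hydroquinone (benzene-1,4-diol) | Oc1ccc(O)cc1 | starting material
2 | 4-methoxyphenol | COc1ccc(O)cc1 | intermediate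
3 | 4,4-dimethoxycyclohexa-2,5-dien-1-one | COC1(OC)C=CC(=O)C=C1 | intermediate
4 | (5R)-4,4-dimethoxy-5-methylcyclohex-2-en-1-one | O=C1C[C@@H](C)C(OC)(OC)C=C1 | intermediate
5 | lithium (3R)-4,4-dimethoxy-3-methylcyclohexa-1,5-dien-1-olate | [Li]OC1=C[C@@H](C)C(OC)(OC)C=C1 | intermediate (not isolated)
6 | (5R,6R)-4,4-dimethoxy-5,6-dimethylcyclohex-2-en-1-one (trans, major; the 6S epimer is carried along) | C[C@H]1C(=O)C=CC(OC)(OC)[C@@H]1C | intermediate
7 | (1-bromovinyl)trimethylsilane | C=C(Br)[Si](C)(C)C | starting material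
8 | acetaldehyde | CC=O | starting material
9 | [1-(trimethylsilyl)ethenyl]magnesium bromide | C=C([Mg]Br)[Si](C)(C)C | intermediate (not isolated)
10 | 3-(trimethylsilyl)but-3-en-2-ol (racemic) | CC(O)C(=C)[Si](C)(C)C | intermediate
11 | 3-(trimethylsilyl)but-3-en-2-one | CC(=O)C(=C)[Si](C)(C)C | intermediate
12 | lithium (3R)-4,4-dimethoxy-2,3-dimethylcyclohexa-1,5-dien-1-olate | CC1=C(O[Li])C=CC(OC)(OC)[C@@H]1C | intermediate (not isolated)
13 | (5R,6R)-4,4-dimethoxy-5,6-dimethyl-6-[3-oxo-2-(trimethylsilyl)butyl]cyclohex-2-en-1-one (both epimers at the silyl-bearing carbon, left open in the SMILES) | CC(=O)C([Si](C)(C)C)C[C@@]1(C)C(=O)C=CC(OC)(OC)[C@@H]1C | intermediate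
14 | (5R,6R)-4,4-dimethoxy-5,6-dimethyl-6-(3-oxobutyl)cyclohex-2-en-1-one | CC(=O)CC[C@@]1(C)C(=O)C=CC(OC)(OC)[C@@H]1C | intermediate (not isolated)
15 | (4aR,5R)-6,6-dimethoxy-4a,5-dimethyl-4,4a,5,6-tetrahydronaphthalen-2(3H)-one | COC1(OC)C=CC2=CC(=O)CC[C@]2(C)[C@H]1C | intermediate
16 | acetone | CC(C)=O | starting material
17 | lithium (4aR,5R)-6,6-dimethoxy-4a,5-dimethyl-4,4a,5,6-tetrahydronaphthalen-2-olate | COC1(OC)C=CC2=CC(O[Li])=CC[C@]2(C)[C@H]1C | intermediate (not isolated)
18 | (4aR,5R)-3-(2-hydroxypropan-2-yl)-6,6-dimethoxy-4a,5-dimethyl-4,4a,5,6-tetrahydronaphthalen-2(3H)-one (both C3 epimers, left open in the SMILES) | COC1(OC)C=CC2=CC(=O)C(C(C)(C)O)C[C@]2(C)[C@H]1C | intermediate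
19 | 2-[(4aR,5R)-6,6-dimethoxy-4a,5-dimethyl-2-oxo-2,3,4,4a,5,6-hexahydronaphthalen-3-yl]propan-2-yl methanesulfonate (both C3 epimers) | COC1(OC)C=CC2=CC(=O)C(C(C)(C)OS(C)(=O)=O)C[C@]2(C)[C@H]1C | intermediate (not isolated)
20 | (4aR,5R)-6,6-dimethoxy-4a,5-dimethyl-3-(propan-2-ylidene)-4,4a,5,6-tetrahydronaphthalen-2(3H)-one | COC1(OC)C=CC2=CC(=O)C(=C(C)C)C[C@]2(C)[C@H]1C | intermediate
21 | (4aR,5R)-4a,5-dimethyl-3-(propan-2-ylidene)-4,4a-dihydronaphthalene-2,6(3H,5H)-dione | O=C1C=CC2=CC(=O)C(=C(C)C)C[C@]2(C)[C@H]1C | intermediate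
22 | (4aR,5R,6S)-6-hydroxy-4a,5-dimethyl-3-(propan-2-ylidene)-4,4a,5,6-tetrahydronaphthalen-2(3H)-one (hydroxyl and both methyls on one face) | O[C@H]1C=CC2=CC(=O)C(=C(C)C)C[C@]2(C)[C@H]1C | intermediate
23 | methyl (E)-4-bromobut-2-enoate | COC(=O)/C=C/CBr | starting material
24 | methyl (E)-4-(diethoxyphosphoryl)but-2-enoate | COC(=O)/C=C/CP(=O)(OCC)OCC | intermediate
25 | (S)-2-methylbutan-1-ol | CC[C@H](C)CO | starting material
26 | (S)-2-methylbutanal | CC[C@H](C)C=O | intermediate
27 | lithium (E)-1-(diethoxyphosphoryl)-4-methoxy-4-oxobut-2-en-1-ide | [Li+].COC(=O)/C=C/[CH-]P(=O)(OCC)OCC | intermediate (not isolated)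
28 | methyl (2E,4E,6S)-6-methylocta-2,4-dienoate | CC[C@H](C)/C=C/C=C/C(=O)OC | intermediate
29 | (2E,4E,6S)-6-methylocta-2,4-dienoic acid | CC[C@H](C)/C=C/C=C/C(=O)O | intermediate
30 | (2E,4E,6S)-6-methylocta-2,4-dienoic 2,4,6-trichlorobenzoic anhydride | CC[C@H](C)/C=C/C=C/C(=O)OC(=O)c1c(Cl)cc(Cl)cc1Cl | intermediate (not isolated)
31 | (1R,2S,8aR)-1,8a-dimethyl-6-oxo-7-(propan-2-ylidene)-1,2,6,7,8,8a-hexahydronaphthalen-2-yl (2E,4E,6S)-6-methylocta-2,4-dienoate (CNP0215744.1) | CC[C@H](C)/C=C/C=C/C(=O)O[C@H]1C=CC2=CC(=O)C(=C(C)C)C[C@]2(C)[C@H]1C | target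

**Totals**
Total step count: 17.
Longest linear sequence: 11 steps (1, 2, 3, 4, 7, 8, 9, 10, 11, 12, 17).

**Three steps most likely to fail**

Step 7 is the first risk. The tetrasubstituted dienolate may add sluggishly, the intermediate enolate may add a second time to the ring enone to give a bicyclo[2.2.2]octanone, or the adduct may revert. The fallback replaces the Michael addition by an SN2 alkylation. It sets out from 6: dienolate 12 is alkylated with but-3-yn-1-yl trifluoromethanesulfonate (THF, −78 → 0 °C) to give (5R,6R)-6-(but-3-yn-1-yl)-4,4-dimethoxy-5,6-dimethylcyclohex-2-en-1-one F1. Markovnikov hydration of the terminal alkyne with Ph3PAuNTf2 (2 mol%) in wet 1,4-dioxane at 40 °C then gives diketone 14, this time isolated. The fallback comes back to the route at 14, which is cyclised to 15 with KOH/MeOH as before.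

Step 12 is the second risk. The torsional preference for axial attack works against the steric bias, so the reduction may give mainly the C6 epimer. The fallback turns that epimer into product by moving the inversion into the coupling. It sets out from 21: the reduction product (4aR,5R,6R)-6-hydroxy-4a,5-dimethyl-3-(propan-2-ylidene)-4,4a,5,6-tetrahydronaphthalen-2(3H)-one F2 is isolated and coupled with acid 29 under Mitsunobu conditions (PPh3, diisopropyl azodicarboxylate, toluene, 0 → 20 °C). Displacement with inversion at C6 gives the ester directly, so the fallback comes back to the route at 31.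

Step 17 is the third risk. The pseudoaxial allylic alcohol, flanked by two methyl groups, may acylate slowly, and the dienoyl donor may isomerise. The fallback attaches a smaller acyl group first and builds the diene on the ester. It sets out from 22, using 24 and 26 from the route. Ester 24 is hydrolysed (LiOH, THF/H2O, 0 °C) to (E)-4-(diethoxyphosphoryl)but-2-enoic acid F3. F3 is coupled to 22 with N,N'-dicyclohexylcarbodiimide and 4-(dimethylamino)pyridine in CH2Cl2 to give (1R,2S,8aR)-1,8a-dimethyl-6-oxo-7-(propan-2-ylidene)-1,2,6,7,8,8a-hexahydronaphthalen-2-yl (E)-4-(diethoxyphosphoryl)but-2-enoate F4. Deprotonation of F4 with LiN(SiMe3)2 (THF, −78 °C) and addition of aldehyde 26 completes the (2E,4E)-diene by Horner–Wadsworth–Emmons olefination, so the fallback comes back to the route at 31.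

**Further compounds**
F1 | step 7 | (5R,6R)-6-(but-3-yn-1-yl)-4,4-dimethoxy-5,6-dimethylcyclohex-2-en-1-one | C#CCC[C@@]1(C)C(=O)C=CC(OC)(OC)[C@@H]1C
F2 | step 12 | (4aR,5R,6R)-6-hydroxy-4a,5-dimethyl-3-(propan-2-ylidene)-4,4a,5,6-tetrahydronaphthalen-2(3H)-one | O[C@@H]1C=CC2=CC(=O)C(=C(C)C)C[C@]2(C)[C@H]1C
F3 | step 17 | (E)-4-(diethoxyphosphoryl)but-2-enoic acid | OC(=O)/C=C/CP(=O)(OCC)OCC
F4 | step 17 | (1R,2S,8aR)-1,8a-dimethyl-6-oxo-7-(propan-2-ylidene)-1,2,6,7,8,8a-hexahydronaphthalen-2-yl (E)-4-(diethoxyphosphoryl)but-2-enoate | CCOP(=O)(OCC)C/C=C/C(=O)O[C@H]1C=CC2=CC(=O)C(=C(C)C)C[C@]2(C)[C@H]1C
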